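## Retrosynthetic overview

- Hippolide C ⇐ unprotected 3-furyl diol. The butenolide, the only ring, is formed last by breaking the furan aromaticity in one pot (¹O₂ [4+2], base-induced endoperoxide fragmentation, NaBH₄).
- Furyl diol ⇐ δ-hydroxy (E)-enoate by DIBAL-H reduction.
- Enoate ⇐ 3-furaldehyde + α-homofarnesyl silyl dienolate. A catalytic enantioselective vinylogous Mukaiyama aldol sets the C–C bond, the (R)-carbinol and the (E)-alkene together.
- Silyl dienolate ⇐ ethyl crotonate + homofarnesyl iodide (deconjugative α-alkylation, then O-silylation).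
- Homofarnesyl iodide ⇐ (2E,6E)-farnesyl bromide + thioanisole (one-carbon homologation through the sulfide).

Assumption: the (R,R)-bisphosphoramide/SiCl₄ catalyst is taken to attack the Re face of 3-furaldehyde, as for other aryl aldehydes; if the sense is opposite, the (S,S)-catalyst is used. LDA is a commercial solution.

## Route

Step 1
Reactants: 1 thioanisole; 2 (2E,6E)-farnesyl bromide
Product: 4 phenyl (3E,7E)-4,8,12-trimethyltrideca-3,7,11-trien-1-yl sulfide (homofarnesyl phenyl sulfide), via (phenylthio)methyllithium 3 (not isolated)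
Conditions: 1, n-BuLi, DABCO, THF, 0 °C; then 2, −78 °C → rt
Reagents that add atoms: n-butyllithium, [Li]CCCC (lithium of 3 only)
Why: α-lithiation of thioanisole and SN2 alkylation of the sulfur-stabilised carbanion at the primary allylic carbon of 2 add the one extra chain carbon without touching the E alkenes.

Step 2
Reactants: 4 homofarnesyl phenyl sulfide
Product: 6 (3E,7E)-1-iodo-4,8,12-trimethyltrideca-3,7,11-triene (homofarnesyl iodide), via sulfonium iodide 5 (not isolated)
Conditions: MeI (excess), NaI, DMF, 75 °C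
Reagents that add atoms: iodomethane, CI (iodine of 6; methyl of 5 only)
Why: S-methylation gives a sulfonium salt whose primary carbon is displaced by iodide (SN2), releasing thioanisole; the alkenes are inert under these neutral conditions.

Step 3
Reactants: 6 homofarnesyl iodide; 7 ethyl (E)-but-2-enoate (ethyl crotonate)
Product: 9 ethyl (5E,9E)-2-ethenyl-6,10,14-trimethylpentadeca-5,9,13-trienoate (racemic), via lithium dienolate 8 (not isolated)
Conditions: 7 (1.5 equiv), LDA, HMPA, THF, −78 °C; then 6, −78 → −20 °C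
Reagents that add atoms: lithium diisopropylamide, [Li+].CC(C)[N-]C(C)C (lithium of 8 only)
Why: deconjugative α-alkylation: the LDA/HMPA-derived crotonate dienolate reacts with the primary iodide at its α-carbon, giving the β,γ-unsaturated ester; the new stereocentre is racemic and is erased in step 4.

Step 4
Reactants: 9 the 2-ethenyl ester
Product: 11 tert-butyl{[(5E,9E)-1-ethoxy-2-ethenyl-6,10,14-trimethylpentadeca-1,5,9,13-tetraen-1-yl]oxy}dimethylsilane (silyl dienolate; C1 E/Z mixture), via lithium ester enolate 10 (not isolated)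
Conditions: LDA, THF, −78 °C; then TBSCl, HMPA, −78 → 0 °C; pentane, filtration under Ar, used crude
Reagents that add atoms: lithium diisopropylamide, [Li+].CC(C)[N-]C(C)C (lithium of 10 only); tert-butyldimethylsilyl chloride, CC(C)(C)[Si](C)(C)Cl
Why: O-silylation of the ester enolate (silyl ketene acetal formation) gives the 2-substituted 1,1-dioxy-1,3-diene; its C1 geometry is not carried into any stereocentre.

Step 5
Reactants: 11 silyl dienolate; 12 furan-3-carbaldehyde
Product: 14 ethyl (2E,5R)-5-(furan-3-yl)-5-hydroxy-2-[(3E,7E)-4,8,12-trimethyltrideca-3,7,11-trien-1-yl]pent-2-enoate, via trichlorosilyl ether 13 (not isolated)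
Conditions: SiCl₄ (1.1 equiv), (R,R)-binaphthyldiamine-derived bisphosphoramide (pentane-1,5-diyl-linked, 5 mol %), i-Pr₂NEt (10 mol %), CH₂Cl₂, −78 °C; then sat. aq NaHCO₃
Reagents that add atoms: silicon tetrachloride, Cl[Si](Cl)(Cl)Cl (SiCl3 of 13 only)
Why: Lewis-base-activated SiCl₄ vinylogous Mukaiyama aldol: the chiral phosphoramide-bound trichlorosilyl cation activates the aldehyde and blocks its Si face, so the terminal γ-carbon of the dienolate adds to the Re face through an open transition state to set the (R)-carbinol, while the s-trans diene gives the (E)-enoate (ester trans to the new CH₂).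

Step 6
Reactants: 14 the δ-hydroxy enoate
Product: 16 (1R,3E,7E,11E)-1-(furan-3-yl)-4-(hydroxymethyl)-8,12,16-trimethylheptadeca-3,7,11,15-tetraen-1-ol, via aluminium dialkoxide 15 (not isolated)
Conditions: DIBAL-H (3.5 equiv), CH₂Cl₂, −78 °C; aq Rochelle salt
Reagents that add atoms: diisobutylaluminium hydride, CC(C)C[AlH]CC(C)C (aluminium groups of 15 only)
Why: 1,2-reduction of the α,β-unsaturated ester to the allylic alcohol (DIBAL-H reduction); the furan, the alkene geometry and the carbinol centre are untouched, and acid is avoided because the furyl carbinol is ionisable.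

Step 7
Reactants: 16 the furyl diol
Product: 20 Hippolide C, 4-[(1R,3E,7E,11E)-1-hydroxy-4-(hydroxymethyl)-8,12,16-trimethylheptadeca-3,7,11,15-tetraen-1-yl]furan-2(5H)-one, via furan endoperoxide 17 (not isolated), via hydroxybutenolide 18 (not isolated), via hydroxy acid 19 (not isolated)
Conditions: O₂, hν (visible), rose bengal (cat.), i-Pr₂NEt, CH₂Cl₂, −78 °C, stopped at furan consumption; then NaBH₄, MeOH, −78 → 0 °C; then 1 M HCl to pH 2–3, rt
Reagents that add atoms: oxygen, O=O
Why: singlet-oxygen [4+2] cycloaddition to the furan outpaces the ene reaction of the trisubstituted alkenes; the hindered base then removes the less hindered C5–H of the endoperoxide (Kornblum–DeLaMare-type fragmentation) to give the 4-substituted 5-hydroxybutenolide, and borohydride reduction of its ring-open aldehyde with acid lactonisation gives the butenolide with CH₂ next to the carbinol, whose stereocentre is not involved.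

## Compound list

1 | thioanisole (methyl phenyl sulfide) | CSc1ccccc1 | starting material
2 | (2E,6E)-farnesyl bromide | CC(C)=CCC/C(C)=C/CC/C(C)=C/CBr | starting material
3 | (phenylthio)methyllithium (not isolated) | [Li]CSc1ccccc1 | intermediate
4 | phenyl (3E,7E)-4,8,12-trimethyltrideca-3,7,11-trien-1-yl sulfide | CC(C)=CCC/C(C)=C/CC/C(C)=C/CCSc1ccccc1 | intermediate
5 | methyl(phenyl)[(3E,7E)-4,8,12-trimethyltrideca-3,7,11-trien-1-yl]sulfonium iodide (not isolated) | CC(C)=CCC/C(C)=C/CC/C(C)=C/CC[S+](C)c1ccccc1.[I-] | intermediate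
6 | (3E,7E)-1-iodo-4,8,12-trimethyltrideca-3,7,11-triene | CC(C)=CCC/C(C)=C/CC/C(C)=C/CCI | intermediate
7 | ethyl (E)-but-2-enoate | C/C=C/C(=O)OCC | starting material
8 | lithium 1-ethoxybuta-1,3-dien-1-olate (not isolated) | [Li+].[O-]C(OCC)=CC=C | intermediate
9 | ethyl (5E,9E)-2-ethenyl-6,10,14-trimethylpentadeca-5,9,13-trienoate (racemic) | CC(C)=CCC/C(C)=C/CC/C(C)=C/CCC(C=C)C(=O)OCC | intermediate
10 | lithium enolate of 9 (not isolated) | [Li+].CC(C)=CCC/C(C)=C/CC/C(C)=C/CCC(C=C)=C([O-])OCC | intermediate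
11 | tert-butyl{[(5E,9E)-1-ethoxy-2-ethenyl-6,10,14-trimethylpentadeca-1,5,9,13-tetraen-1-yl]oxy}dimethylsilane (C1 E/Z mixture) | CC(C)=CCC/C(C)=C/CC/C(C)=C/CCC(C=C)=C(OCC)O[Si](C)(C)C(C)(C)C | intermediate
12 | furan-3-carbaldehyde | O=Cc1ccoc1 | starting material
13 | trichlorosilyl ether of 14 (not isolated) | CC(C)=CCC/C(C)=C/CC/C(C)=C/CC/C(=C\C[C@@H](O[Si](Cl)(Cl)Cl)c1ccoc1)C(=O)OCC | intermediate
14 | ethyl (2E,5R)-5-(furan-3-yl)-5-hydroxy-2-[(3E,7E)-4,8,12-trimethyltrideca-3,7,11-trien-1-yl]pent-2-enoate | CC(C)=CCC/C(C)=C/CC/C(C)=C/CC/C(=C\C[C@@H](O)c1ccoc1)C(=O)OCC | intermediate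
15 | O,O'-bis(diisobutylaluminium) dialkoxide of 16 (not isolated) | CC(C)=CCC/C(C)=C/CC/C(C)=C/CC/C(=C\C[C@@H](O[Al](CC(C)C)CC(C)C)c1ccoc1)CO[Al](CC(C)C)CC(C)C | intermediate
16 | (1R,3E,7E,11E)-1-(furan-3-yl)-4-(hydroxymethyl)-8,12,16-trimethylheptadeca-3,7,11,15-tetraen-1-ol | CC(C)=CCC/C(C)=C/CC/C(C)=C/CC/C(=C\C[C@@H](O)c1ccoc1)CO | intermediate
17 | (1R,3E,7E,11E)-4-(hydroxymethyl)-8,12,16-trimethyl-1-(2,3,7-trioxabicyclo[2.2.1]hept-5-en-5-yl)heptadeca-3,7,11,15-tetraen-1-ol (both bridgehead diastereomers; not isolated) | CC(C)=CCC/C(C)=C/CC/C(C)=C/CC/C(=C\C[C@@H](O)C1=CC2OOC1O2)CO | intermediate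
18 | 5-hydroxy-4-[(1R,3E,7E,11E)-1-hydroxy-4-(hydroxymethyl)-8,12,16-trimethylheptadeca-3,7,11,15-tetraen-1-yl]furan-2(5H)-one (C5 epimers; not isolated) | CC(C)=CCC/C(C)=C/CC/C(C)=C/CC/C(=C\C[C@@H](O)C1=CC(=O)OC1O)CO | intermediate
19 | (2E,4R,6E,10E,14E)-4-hydroxy-3,7-bis(hydroxymethyl)-11,15,19-trimethylicosa-2,6,10,14,18-pentaenoic acid (CO₂H cis to the C3 CH₂OH; not isolated) | CC(C)=CCC/C(C)=C/CC/C(C)=C/CC/C(=C\C[C@@H](O)/C(CO)=C/C(=O)O)CO | intermediate
20 | Hippolide C, 4-[(1R,3E,7E,11E)-1-hydroxy-4-(hydroxymethyl)-8,12,16-trimethylheptadeca-3,7,11,15-tetraen-1-yl]furan-2(5H)-one | CC(C)=CCC/C(C)=C/CC/C(C)=C/CC/C(=C\C[C@@H](O)C1=CC(=O)OC1)CO | target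

## Step count and risks

Total steps: 7. Longest linear sequence: 7 (steps 1–7; furan-3-carbaldehyde enters at step 5).

Most likely to fail, first: step 5. The α-homofarnesyl dienolate is bulkier than the known α-methyl case, enantioselectivity on 3-furaldehyde is untested, and SiCl₄/HCl traces could attack the polyene or furan. The fallback replaces the vinylogous aldol by reagent-controlled allylation plus Wittig olefination; it sets out from 12 and 6 and rejoins the route at 14. Aldehyde 12 is allylated with (+)-Ipc₂B(allyl) (Et₂O, −78 °C; NaOH/H₂O₂), the enantiomer that attacks the Re face of aryl aldehydes, to give (R)-1-(furan-3-yl)but-3-en-1-ol F1. OsO₄ (cat.)/NaIO₄/2,6-lutidine cleaves the terminal alkene to (R)-3-(furan-3-yl)-3-hydroxypropanal F2, used at once. Separately, iodide 6 alkylates ethyl (triphenylphosphoranylidene)acetate (toluene, 90 °C) to [(5E,9E)-1-ethoxy-6,10,14-trimethyl-1-oxopentadeca-5,9,13-trien-2-yl]triphenylphosphonium iodide F3. Aqueous NaOH converts this into ethyl (5E,9E)-6,10,14-trimethyl-2-(triphenyl-λ5-phosphanylidene)pentadeca-5,9,13-trienoate F4. Wittig reaction of F2 with F4 (CH₂Cl₂, rt) gives 14 with the (E) geometry typical of α-substituted stabilised ylides.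

Second: step 7. Singlet oxygen can also attack the four trisubstituted alkenes by the ene reaction, and the base-controlled regiochemistry could erode on this substrate. The fallback uses silicon-directed furan oxidation; it sets out from 12 and rejoins the route at 18. Aldehyde 12 is masked in situ as its lithium morpholide adduct, lithiated at C5 with s-BuLi and silylated with Et₃SiCl to give 5-(triethylsilyl)furan-3-carbaldehyde F5. The step 5 conditions with 11 give ethyl (2E,5R)-5-hydroxy-5-[5-(triethylsilyl)furan-3-yl]-2-[(3E,7E)-4,8,12-trimethyltrideca-3,7,11-trien-1-yl]pent-2-enoate F6. The step 6 conditions give (1R,3E,7E,11E)-4-(hydroxymethyl)-8,12,16-trimethyl-1-[5-(triethylsilyl)furan-3-yl]heptadeca-3,7,11,15-tetraen-1-ol F7. Photooxygenation of the more reactive 2-silylfuran without amine (O₂, hν, rose bengal, CH₂Cl₂/MeOH, −78 °C) goes by silyl migration in the endoperoxide and gives 18 regiospecifically (carbonyl at the former silyl carbon). NaBH₄ and acid as in step 7 then give 20.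

Third: step 3. The basic dienolate can eliminate HI from the homoallylic iodide (conjugated diene), and some γ- or dialkylation is possible. The fallback builds the same dienolate by olefination instead of deconjugative alkylation; it sets out from 6 and rejoins the route at 11. The less basic anion of triethyl phosphonoacetate (NaH, DMF, 50 °C) is alkylated by 6 to give ethyl (5E,9E)-2-(diethoxyphosphoryl)-6,10,14-trimethylpentadeca-5,9,13-trienoate F8. Horner–Wadsworth–Emmons reaction with acetaldehyde (NaH, THF, 0 °C) gives ethyl (5E,9E)-2-ethylidene-6,10,14-trimethylpentadeca-5,9,13-trienoate F9 as a 2E/2Z mixture. Both isomers undergo γ-deprotonation with LDA/HMPA to the same lithium dienolate 10, and TBSCl then gives 11.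

## Further compounds

F1 | step 5 | (R)-1-(furan-3-yl)but-3-en-1-ol | C=CC[C@@H](O)c1ccoc1
F2 | step 5 | (R)-3-(furan-3-yl)-3-hydroxypropanal | O=CC[C@@H](O)c1ccoc1
F3 | step 5 | [(5E,9E)-1-ethoxy-6,10,14-trimethyl-1-oxopentadeca-5,9,13-trien-2-yl]triphenylphosphonium iodide | CC(C)=CCC/C(C)=C/CC/C(C)=C/CCC(C(=O)OCC)[P+](c1ccccc1)(c1ccccc1)c1ccccc1.[I-]
F4 | step 5 | ethyl (5E,9E)-6,10,14-trimethyl-2-(triphenyl-λ5-phosphanylidene)pentadeca-5,9,13-trienoate | CC(C)=CCC/C(C)=C/CC/C(C)=C/CCC(C(=O)OCC)=P(c1ccccc1)(c1ccccc1)c1ccccc1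
F5 | step 7 | 5-(triethylsilyl)furan-3-carbaldehyde | O=Cc1coc([Si](CC)(CC)CC)c1
F6 | step 7 | ethyl (2E,5R)-5-hydroxy-5-[5-(triethylsilyl)furan-3-yl]-2-[(3E,7E)-4,8,12-trimethyltrideca-3,7,11-trien-1-yl]pent-2-enoate | CC(C)=CCC/C(C)=C/CC/C(C)=C/CC/C(=C\C[C@@H](O)c1coc([Si](CC)(CC)CC)c1)C(=O)OCC
F7 | step 7 | (1R,3E,7E,11E)-4-(hydroxymethyl)-8,12,16-trimethyl-1-[5-(triethylsilyl)furan-3-yl]heptadeca-3,7,11,15-tetraen-1-ol | CC(C)=CCC/C(C)=C/CC/C(C)=C/CC/C(=C\C[C@@H](O)c1coc([Si](CC)(CC)CC)c1)CO
F8 | step 3 | ethyl (5E,9E)-2-(diethoxyphosphoryl)-6,10,14-trimethylpentadeca-5,9,13-trienoate | CC(C)=CCC/C(C)=C/CC/C(C)=C/CCC(C(=O)OCC)P(=O)(OCC)OCC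
F9 | step 3 | ethyl (5E,9E)-2-ethylidene-6,10,14-trimethylpentadeca-5,9,13-trienoate (2E/2Z mixture) | CC(C)=CCC/C(C)=C/CC/C(C)=C/CCC(=CC)C(=O)OCC
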